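Retrosynthesis: the hydroperoxide comes from an ene reaction of a prenyl ketone, the C7–C9 bond from acylation of a 1-stannylvinyl group on C1, the ester from a C6 carbinol; with C7 taken back to CO2H and C3 to C=O, the ring is cut at C5–C6 and C3–C4 to give propanal and dimethyl itaconate.
Enabling feature: after these adjustments the six-membered ring is a 2-methylcyclohexane-1,3-dione with a mirror plane through C4 and C1, in which C5(=O)–C6–C1–C7(=O) is a 1,4-dicarbonyl (acyl anion plus acceptor, Stetter) and C3(=O)–C4–C5(=O) a 1,3-dicarbonyl (Claisen).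
Forward order: the carbocycle forms first in one pot (C5–C6, then C3–C4); a lactone bridge C4–O–C7(=O)–C1, absent from the target, is then made and later opened to free C4–OH and turn C7 into an alkyne; the side chain is joined last.
Stereochemistry: the bridge forces C4–O cis to C7; one CBS reduction of one of the two enantiotopic ketones of the achiral trione sets C3 and with it the absolute configuration at C4 and C1; C6–O is then introduced trans to the C1 substituent under substrate control and is the stable epimer.
Key step: step 1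

Remark: atoms are numbered as in the target (C1 carries the side chain, C2 is CH2, C3 the secondary carbinol, C4 the methyl carbinol, C5 the ketone, C6 the acyloxy carbon; side chain C7(=C8H2)–C9(=O)–C10=C11–C12); in the mirror-symmetric compounds 4 to 6 the positions C3/C5 and C2/C6 are equivalent, and 1, 2, 16 and all reagents are taken to be commercial.

Step 1
Reactants: 1 propanal, 2 dimethyl itaconate
Product: 5 4-methyl-3,5-dioxocyclohexane-1-carboxylic acid, via keto diester 3 (not isolated), via dione ester 4 (not isolated)
Conditions: 3-benzyl-5-(2-hydroxyethyl)-4-methylthiazolium chloride (10 mol %), Et3N (0.3 equiv), 1,4-dioxane, 70 °C, sealed vessel; then NaOMe (2.5 equiv), MeOH, 65 °C; then 2 M NaOH, rt; then 6 M HCl to pH 1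
Reagents that add atoms: sodium hydroxide, [Na+].[OH-]
Why: The thiazol-2-ylidene adds to propanal to give a nucleophilic enaminol (acyl anion equivalent) that adds 1,4 to the unsubstituted methylene terminus of 2 (Stetter reaction, C5–C6) and, after proton transfer and loss of the carbene, leaves keto diester 3. Methoxide then forms the enolate of the ethyl ketone at its CH2 group (C4), which attacks the CH2CO2Me ester carbonyl (C3) in an intramolecular Claisen (Dieckmann-type) condensation (C3–C4) that is drawn forward by the stabilized enolate of the 2-methyl-1,3-dione 4, and hydroxide finally cleaves the remaining methyl ester. The closest known chemistry is the thiazolium-catalysed addition of aliphatic aldehydes to acrylates and the base-mediated cyclization of acetonylsuccinic esters to 3,5-dioxocyclohexanecarboxylates. The six-membered ring closes in the 6-(enolexo)-exo-trig mode. No stereocentre survives the step, because C4 is enolized and C1 lies on the mirror plane of the dione, so 5 is achiral. The selectivity needed is ring size, six-membered closure onto the primary ester C3 against five-membered closure onto the hindered ester C7, and it should be secured by the lower strain of the cyclohexane-1,3-dione, the unhindered CH2CO2Me carbonyl and the reversibility of the Claisen step, while the Stetter step has only one unsubstituted acceptor terminus and the self-addition of 1 is reversible.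

Step 2
Reactants: 5 4-methyl-3,5-dioxocyclohexane-1-carboxylic acid
Product: 6 1-methyl-2-oxabicyclo[2.2.2]octane-3,6,7-trione
Conditions: PhIO (iodosylbenzene, 1.2 equiv), 4 Å molecular sieves, CH2Cl2/MeCN, 0 °C to rt
Reagents that add atoms: none
Why: Oxidative α-acyloxylation of a 1,3-diketone by a trivalent iodine reagent, run intramolecularly as a lactonization, in which the enol of 5 and its own carboxyl group bind to iodine and loss of iodobenzene joins the carboxylate oxygen to C4, which is possible only on the ring face that carries C7, so the C4–O bond is necessarily cis to C7 and the bridged product keeps the mirror plane.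

Step 3
Reactants: 6 1-methyl-2-oxabicyclo[2.2.2]octane-3,6,7-trione
Product: 7 (1S,4R,7R)-7-hydroxy-1-methyl-2-oxabicyclo[2.2.2]octane-3,6-dione
Conditions: (S)-2-methyl-CBS-oxazaborolidine (0.2 equiv), BH3·SMe2 (0.6 equiv), THF, −40 °C; MeOH quench
Reagents that add atoms: none
Why: Corey–Bakshi–Shibata reduction used as a desymmetrization of the achiral trione, in which the catalyst takes the quaternary C4 as the large group and delivers hydride to give an (R)-carbinol, and only at one of the two enantiotopic ketones does that sense coincide with approach through the open gap beside the lactone bridge (no inward hydrogen) instead of the gap beside the CH2 of the other keto bridge, so that the C3 hydroxyl should stand anti to the lactone oxygen and the single event fixes C3 and with it the absolute configuration at C4 and C1.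

Step 4
Reactants: 7 (1S,4R,7R)-7-hydroxy-1-methyl-2-oxabicyclo[2.2.2]octane-3,6-dione
Product: 8 (1S,4R,7R)-1-methyl-6,7-bis[(triethylsilyl)oxy]-2-oxabicyclo[2.2.2]oct-5-en-3-one
Conditions: Et3SiOTf (2.5 equiv), Et3N (4 equiv), CH2Cl2, −78 to 0 °C
Reagents that add atoms: triethylsilyl trifluoromethanesulfonate, CC[Si](CC)(CC)OS(=O)(=O)C(F)(F)F
Why: Silylation with a silyl triflate and an amine base, which turns the C3 hydroxyl into a silyl ether (blocking retro-aldol cleavage of C3–C4 in the basic steps that follow) and the C5 ketone, enolizable only towards C6 because C4 is quaternary, into a silyl enol ether that masks it from the hydride of step 5, without touching a stereocentre.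

Step 5
Reactants: 8 (1S,4R,7R)-1-methyl-6,7-bis[(triethylsilyl)oxy]-2-oxabicyclo[2.2.2]oct-5-en-3-one
Product: 10 (2S,3R,5R)-5-ethynyl-2-hydroxy-2-methyl-3-[(triethylsilyl)oxy]cyclohexan-1-one, via lactol 9 (not isolated)
Conditions: iBu2AlH (1.2 equiv), CH2Cl2, −78 °C; then MeOH, K2CO3 (3 equiv), dimethyl (1-diazo-2-oxopropyl)phosphonate (1.5 equiv), −78 °C to rt
Reagents that add atoms: dimethyl (1-diazo-2-oxopropyl)phosphonate, CC(=O)C(=[N+]=[N-])P(=O)(OC)OC
Why: Partial reduction of the lactone to lactol 9 followed in the same flask by Ohira–Bestmann (Seyferth–Gilbert) homologation of its open hydroxy aldehyde form should give the terminal alkyne and free the C4 hydroxyl, while the methanolic carbonate cleaves the silyl enol ether back to the C5 ketone, and C1 keeps its configuration provided the aldehyde, held mostly as the bridged lactol, is homologated faster than it enolizes.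

Step 6
Reactants: 10 (2S,3R,5R)-5-ethynyl-2-hydroxy-2-methyl-3-[(triethylsilyl)oxy]cyclohexan-1-one
Product: 13 (2S,3R,5S,6S)-5-ethynyl-2,6-dihydroxy-2-methyl-3-[(triethylsilyl)oxy]cyclohexan-1-one, via silyl enol ether 11 (not isolated), via silyloxy ketone 12 (not isolated)
Conditions: Me3SiOTf (2.5 equiv), Et3N (4 equiv), CH2Cl2, 0 °C; then mCPBA (1.1 equiv), hexane/CH2Cl2, −20 °C; then 0.5 M HCl, THF, 0 °C
Reagents that add atoms: 3-chloroperoxybenzoic acid (mCPBA), OOC(=O)c1cccc(Cl)c1
Why: Rubottom oxidation, in which the silyl enol ether 11 (possible only towards C6) is epoxidized on the face opposite the pseudo-axial C4 silyloxy group and the C1 ethynyl group, silyl migration gives 12 and dilute acid removes the trimethylsilyl groups, so the new C6 hydroxyl should be trans to the C1 substituent, which is also the diequatorial arrangement favoured at equilibrium since C6 is epimerizable.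

Step 7
Reactants: 13 (2S,3R,5S,6S)-5-ethynyl-2,6-dihydroxy-2-methyl-3-[(triethylsilyl)oxy]cyclohexan-1-one
Product: 14 (1S,3S,4R,6S)-6-ethynyl-3-hydroxy-3-methyl-2-oxo-4-[(triethylsilyl)oxy]cyclohexyl 3-methylbutanoate
Conditions: 3-methylbutanoyl chloride (1.2 equiv), pyridine, DMAP (0.05 equiv), CH2Cl2, 0 °C
Reagents that add atoms: 3-methylbutanoyl chloride, CC(C)CC(=O)Cl
Why: Esterification of the secondary C6 hydroxyl with an acid chloride under nucleophilic catalysis, which should leave the hindered tertiary C4 hydroxyl untouched and forms no stereocentre.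

Step 8
Reactants: 14 (1S,3S,4R,6S)-6-ethynyl-3-hydroxy-3-methyl-2-oxo-4-[(triethylsilyl)oxy]cyclohexyl 3-methylbutanoate
Product: 15 (1S,3S,4R,6R)-3-hydroxy-3-methyl-2-oxo-6-[1-(tributylstannyl)ethenyl]-4-[(triethylsilyl)oxy]cyclohexyl 3-methylbutanoate
Conditions: Bu3SnH (1.5 equiv), Mo(CO)3(CNtBu)3 (5 mol %), hydroquinone (0.1 equiv), THF, 55 °C
Reagents that add atoms: tributylstannane, CCCC[SnH](CCCC)CCCC
Why: Molybdenum-catalysed hydrostannation of the terminal alkyne, which is known to place tin on the internal carbon and so should give the 1-stannylvinyl group on C1, while the radical inhibitor keeps the tin hydride from reducing the α-acyloxy ketone, and no stereocentre is formed.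

Step 9
Reactants: 16 4-methylpent-3-enoic acid
Product: 17 4-methylpent-3-enoyl chloride
Conditions: (COCl)2 (1.2 equiv), DMF (cat), CH2Cl2, 0 °C to rt
Reagents that add atoms: oxalyl chloride, ClC(=O)C(=O)Cl
Why: Conversion of a carboxylic acid into its acid chloride through the chloroiminium salt formed from DMF, under base-free conditions that should keep the β,γ-double bond in place.

Step 10
Reactants: 15 (1S,3S,4R,6R)-3-hydroxy-3-methyl-2-oxo-6-[1-(tributylstannyl)ethenyl]-4-[(triethylsilyl)oxy]cyclohexyl 3-methylbutanoate, 17 4-methylpent-3-enoyl chloride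
Product: 18 (1S,3S,4R,6S)-3-hydroxy-3-methyl-6-(6-methyl-3-oxohepta-1,5-dien-2-yl)-2-oxo-4-[(triethylsilyl)oxy]cyclohexyl 3-methylbutanoate
Conditions: Pd2(dba)3 (5 mol %), tri(2-furyl)phosphine (20 mol %), CO (1 atm), THF, 50 °C
Reagents that add atoms: none
Why: Stille acylation, in which oxidative addition of 17 to zerovalent palladium, transfer of the alkenyl group from tin and reductive elimination form the C7–C9 bond with the 1,1-disubstituted alkene intact, the CO atmosphere serving only to hold back decarbonylation of the β,γ-unsaturated acylpalladium intermediate, and no stereocentre is formed.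

Step 11
Reactants: 18 (1S,3S,4R,6S)-3-hydroxy-3-methyl-6-(6-methyl-3-oxohepta-1,5-dien-2-yl)-2-oxo-4-[(triethylsilyl)oxy]cyclohexyl 3-methylbutanoate
Product: 19 (1S,3S,4R,6S)-3,4-dihydroxy-3-methyl-6-(6-methyl-3-oxohepta-1,5-dien-2-yl)-2-oxocyclohexyl 3-methylbutanoate
Conditions: HF·pyridine, pyridine, THF, 0 °C
Reagents that add atoms: none
Why: Fluoride-mediated cleavage of the triethylsilyl ether under buffered conditions that should leave the ester, the tertiary α-ketol and the β,γ-unsaturated ketone unchanged and touch no stereocentre.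

Step 12
Reactants: 19 (1S,3S,4R,6S)-3,4-dihydroxy-3-methyl-6-(6-methyl-3-oxohepta-1,5-dien-2-yl)-2-oxocyclohexyl 3-methylbutanoate
Product: 20 (1S,3S,4R,6S)-6-[(4E)-6-hydroperoxy-6-methyl-3-oxohepta-1,4-dien-2-yl]-3,4-dihydroxy-3-methyl-2-oxocyclohexyl 3-methylbutanoate
Conditions: O2, tetraphenylporphyrin (1 mol %), visible light, CH2Cl2, −20 °C
Reagents that add atoms: dioxygen, O=O
Why: Schenck ene reaction of singlet oxygen with the trisubstituted alkene, in which oxygen bonds to C12 and takes a hydrogen from C10, which lies on the more substituted side of the alkene and is activated by the C9 carbonyl, so that the double bond should move to C10=C11 in conjugation with the ketone as the E isomer, while the electron-poor C7=C8 alkene does not react and no ring stereocentre is touched.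

Compound list
1 | propanal | CCC=O | starting material
2 | dimethyl itaconate (dimethyl 2-methylidenebutanedioate) | C=C(CC(=O)OC)C(=O)OC | starting material
3 | dimethyl 2-(2-oxobutyl)butanedioate (racemic, formed in the flask) | CCC(=O)CC(CC(=O)OC)C(=O)OC | intermediate
4 | methyl 4-methyl-3,5-dioxocyclohexane-1-carboxylate (enolized dione, formed in the flask) | CC1C(=O)CC(CC1=O)C(=O)OC | intermediate
5 | 4-methyl-3,5-dioxocyclohexane-1-carboxylic acid (enolized dione, achiral) | CC1C(=O)CC(CC1=O)C(=O)O | intermediate
6 | 1-methyl-2-oxabicyclo[2.2.2]octane-3,6,7-trione (achiral; lactone oxygen on C4, lactone carbonyl C7 on C1) | CC12OC(=O)C(CC1=O)CC2=O | intermediate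
7 | (1S,4R,7R)-7-hydroxy-1-methyl-2-oxabicyclo[2.2.2]octane-3,6-dione (C3 hydroxyl anti to the lactone oxygen) | O=C2[C@@H]1C[C@@H](O)[C@](C)(O2)C(=O)C1 | intermediate
8 | (1S,4R,7R)-1-methyl-6,7-bis[(triethylsilyl)oxy]-2-oxabicyclo[2.2.2]oct-5-en-3-one | O=C2[C@@H]1C[C@@H](O[Si](CC)(CC)CC)[C@](C)(O2)C(O[Si](CC)(CC)CC)=C1 | intermediate
9 | (1S,4R,7R)-1-methyl-6,7-bis[(triethylsilyl)oxy]-2-oxabicyclo[2.2.2]oct-5-en-3-ol (lactol, both epimers at the lactol carbon, formed in the flask) | OC2[C@@H]1C[C@@H](O[Si](CC)(CC)CC)[C@](C)(O2)C(O[Si](CC)(CC)CC)=C1 | intermediate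
10 | (2S,3R,5R)-5-ethynyl-2-hydroxy-2-methyl-3-[(triethylsilyl)oxy]cyclohexan-1-one | C#C[C@@H]1C[C@@H](O[Si](CC)(CC)CC)[C@](C)(O)C(=O)C1 | intermediate
11 | C4 trimethylsilyl ether and C5 trimethylsilyl enol ether (C5=C6) of 10, configuration unchanged (formed in the flask) | C#C[C@@H]1C[C@@H](O[Si](CC)(CC)CC)[C@](C)(O[Si](C)(C)C)C(O[Si](C)(C)C)=C1 | intermediate
12 | C5 ketone from 11 with trimethylsilyloxy groups at C4 and C6, the C6 oxygen trans to the ethynyl group (formed in the flask) | C#C[C@@H]1C[C@@H](O[Si](CC)(CC)CC)[C@](C)(O[Si](C)(C)C)C(=O)[C@H]1O[Si](C)(C)C | intermediate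
13 | (2S,3R,5S,6S)-5-ethynyl-2,6-dihydroxy-2-methyl-3-[(triethylsilyl)oxy]cyclohexan-1-one | C#C[C@@H]1C[C@@H](O[Si](CC)(CC)CC)[C@](C)(O)C(=O)[C@H]1O | intermediate
14 | (1S,3S,4R,6S)-6-ethynyl-3-hydroxy-3-methyl-2-oxo-4-[(triethylsilyl)oxy]cyclohexyl 3-methylbutanoate | C#C[C@@H]1C[C@@H](O[Si](CC)(CC)CC)[C@](C)(O)C(=O)[C@H]1OC(=O)CC(C)C | intermediate
15 | (1S,3S,4R,6R)-3-hydroxy-3-methyl-2-oxo-6-[1-(tributylstannyl)ethenyl]-4-[(triethylsilyl)oxy]cyclohexyl 3-methylbutanoate | C=C([Sn](CCCC)(CCCC)CCCC)[C@@H]1C[C@@H](O[Si](CC)(CC)CC)[C@](C)(O)C(=O)[C@H]1OC(=O)CC(C)C | intermediate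
16 | 4-methylpent-3-enoic acid | CC(C)=CCC(=O)O | starting material
17 | 4-methylpent-3-enoyl chloride | CC(C)=CCC(=O)Cl | intermediate
18 | (1S,3S,4R,6S)-3-hydroxy-3-methyl-6-(6-methyl-3-oxohepta-1,5-dien-2-yl)-2-oxo-4-[(triethylsilyl)oxy]cyclohexyl 3-methylbutanoate | C=C(C(=O)CC=C(C)C)[C@@H]1C[C@@H](O[Si](CC)(CC)CC)[C@](C)(O)C(=O)[C@H]1OC(=O)CC(C)C | intermediate
19 | (1S,3S,4R,6S)-3,4-dihydroxy-3-methyl-6-(6-methyl-3-oxohepta-1,5-dien-2-yl)-2-oxocyclohexyl 3-methylbutanoate | C=C(C(=O)CC=C(C)C)[C@@H]1C[C@@H](O)[C@](C)(O)C(=O)[C@H]1OC(=O)CC(C)C | intermediate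
20 | (1S,3S,4R,6S)-6-[(4E)-6-hydroperoxy-6-methyl-3-oxohepta-1,4-dien-2-yl]-3,4-dihydroxy-3-methyl-2-oxocyclohexyl 3-methylbutanoate | C=C(C(=O)/C=C/C(C)(C)OO)[C@@H]1C[C@@H](O)[C@](C)(O)C(=O)[C@H]1OC(=O)CC(C)C | target

Total step count: 12. Longest linear sequence: 11 steps (steps 1 to 8 and 10 to 12); step 9 prepares the acid chloride for step 10.

Steps most likely to fail

Step 2. The carboxylate may fail to reach C4 across the ring through the boat-like arrangement, so that intermolecular oxygen transfer or ester oligomers take over. The fallback sets out from 5: hydroxylation of the enolized dione at C4 with dimethyldioxirane (acetone, 0 °C) should give 4-hydroxy-4-methyl-3,5-dioxocyclohexane-1-carboxylic acid F1 as a cis/trans mixture. Carboxyl activation (2,4,6-trichlorobenzoyl chloride, Et3N, DMAP, toluene) then closes the lactone, which only the cis acid can do, while the trans acid is fed in by epimerization at C1 of the activated acyl species. This returns to the route at 6.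

Step 3. Facial discrimination between the two flanks of the bicyclic ketone may be poor, which would erode the diastereoselectivity (C3 hydroxyl syn to the lactone oxygen) though not the sense of the carbinol configuration. The fallback sets out from 6: acid-catalysed methanolysis (TsOH, MeOH) opens the lactone to methyl cis-4-hydroxy-4-methyl-3,5-dioxocyclohexane-1-carboxylate F2. A ketoreductase chosen by screening (NADPH, glucose and glucose dehydrogenase, phosphate buffer, pH 7) should reduce one enantiotopic ketone with enzyme control of site and face to methyl (1R,3R,4S)-3,4-dihydroxy-4-methyl-5-oxocyclohexane-1-carboxylate F3. TsOH in toluene at 80 °C closes the lactone again and returns to the route at 7.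

Step 12. Hydrogen abstraction from the (Z)-methyl group on C12 may compete with abstraction from C10 and give the secondary hydroperoxide with an isopropenyl end, a loss that would fall on the last intermediate. The fallback sets out from 15 and moves the ene reaction to acid 16, where regioisomers can be separated on scale, to give (E)-4-hydroperoxy-4-methylpent-2-enoic acid F4. Et3SiCl and imidazole give triethylsilyl (E)-4-methyl-4-[(triethylsilyl)peroxy]pent-2-enoate F5, and oxalyl chloride with catalytic DMF turns the silyl ester into (E)-4-methyl-4-[(triethylsilyl)peroxy]pent-2-enoyl chloride F6. Stille acylation of 15 with this chloride under phosphine-free conditions (Pd2(dba)3, AsPh3, THF), chosen to spare the peroxide, should give (1S,3S,4R,6S)-3-hydroxy-3-methyl-6-{(4E)-6-methyl-3-oxo-6-[(triethylsilyl)peroxy]hepta-1,4-dien-2-yl}-2-oxo-4-[(triethylsilyl)oxy]cyclohexyl 3-methylbutanoate F7. HF·pyridine removes both silyl groups and returns to the route at 20.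

Further compounds
F1 | step 2 | 4-hydroxy-4-methyl-3,5-dioxocyclohexane-1-carboxylic acid (cis/trans mixture) | CC1(O)C(=O)CC(CC1=O)C(=O)O
F2 | step 3 | methyl cis-4-hydroxy-4-methyl-3,5-dioxocyclohexane-1-carboxylate (hydroxyl cis to the ester, achiral) | COC(=O)[C@@H]1CC(=O)[C@](C)(O)C(=O)C1
F3 | step 3 | methyl (1R,3R,4S)-3,4-dihydroxy-4-methyl-5-oxocyclohexane-1-carboxylate | COC(=O)[C@@H]1C[C@@H](O)[C@](C)(O)C(=O)C1
F4 | step 12 | (E)-4-hydroperoxy-4-methylpent-2-enoic acid | CC(C)(OO)/C=C/C(=O)O
F5 | step 12 | triethylsilyl (E)-4-methyl-4-[(triethylsilyl)peroxy]pent-2-enoate | CC(C)(OO[Si](CC)(CC)CC)/C=C/C(=O)O[Si](CC)(CC)CC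
F6 | step 12 | (E)-4-methyl-4-[(triethylsilyl)peroxy]pent-2-enoyl chloride | CC(C)(OO[Si](CC)(CC)CC)/C=C/C(=O)Cl
F7 | step 12 | (1S,3S,4R,6S)-3-hydroxy-3-methyl-6-{(4E)-6-methyl-3-oxo-6-[(triethylsilyl)peroxy]hepta-1,4-dien-2-yl}-2-oxo-4-[(triethylsilyl)oxy]cyclohexyl 3-methylbutanoate | C=C(C(=O)/C=C/C(C)(C)OO[Si](CC)(CC)CC)[C@@H]1C[C@@H](O[Si](CC)(CC)CC)[C@](C)(O)C(=O)[C@H]1OC(=O)CC(C)C
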